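**Assumption:** the target SMILES has no stereocentres and no E/Z-defined alkene, so the compound is achiral and "single enantiomer" requires no stereocontrol. The route has not been run; it is designed by analogy to known acylphloroglucinol chemistry.

## Retrosynthetic overview

1. The pyran ring is the only ring formed and it is formed last: prenal annulation of triphenol 9 at its single free aromatic CH, closing through the para-oxygen.
2. Triphenol 9 comes from global MOM removal of methyl ether 8, whose OMe is placed on the phenol released by the rearrangement below.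
3. The C-prenyl group comes from a para-Claisen–Cope shift of aryl prenyl ether 6, which puts prenyl between the two OMOM groups and para to the future OMe.
4. Ether 6 comes from the symmetrical 2,4,6-trihydroxybenzophenone 3 by tris-MOM protection (one chelated OH is left) and O-prenylation.
5. Benzophenone 3 comes from phloroglucinol and 4-hydroxybenzonitrile (Houben–Hoesch); both benzene rings are purchased.

## Route

**Step 1**
Reactants: 1 phloroglucinol; 2 4-hydroxybenzonitrile
Product: 3 (4-hydroxyphenyl)(2,4,6-trihydroxyphenyl)methanone
Conditions: ZnCl2, HCl(g), Et2O, 0 °C → rt; then H2O, 100 °C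
Reagents that add atoms: water, O (becomes the ketone oxygen; the nitrile N is lost as NH4Cl)
Why: Houben–Hoesch acylation of the very electron-rich, C3-symmetric phloroglucinol gives a single mono-ketimine that hydrolyses to the ketone.

**Step 2**
Reactants: 3
Product: 4 [2-hydroxy-4,6-bis(methoxymethoxy)phenyl][4-(methoxymethoxy)phenyl]methanone
Conditions: MOMCl (3.3 equiv), i-Pr2NEt, CH2Cl2/DMF, 0 °C → rt
Reagents that add atoms: MOMCl, COCCl
Why: Chemoselective O-alkylation caps the two non-chelated phenols and one of the two equivalent chelated phenols, while the last OH stays free because it is strongly hydrogen-bonded to the carbonyl.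

**Step 3**
Reactants: 4; 5 3-methylbut-2-en-1-ol (prenol)
Product: 6 [2,4-bis(methoxymethoxy)-6-(3-methylbut-2-enyloxy)phenyl][4-(methoxymethoxy)phenyl]methanone
Conditions: PPh3, DIAD, THF, 0 °C → rt
Reagents that add atoms: none (besides reactant 5)
Why: Mitsunobu etherification alkylates the chelated phenol under neutral conditions with SN2 delivery, giving the unrearranged O-prenyl ether.

**Step 4**
Reactants: 6
Product: 7 [6-hydroxy-2,4-bis(methoxymethoxy)-3-(3-methylbut-2-enyl)phenyl][4-(methoxymethoxy)phenyl]methanone
Conditions: PhNEt2, 200 °C, sealed tube
Reagents that add atoms: none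
Why: Tandem aromatic Claisen/Cope (para-Claisen) rearrangement moves the prenyl, with double allyl inversion, to the carbon para to the ether oxygen, which is the position between the two OMOM groups, and regenerates the chelated phenol.

**Step 5**
Reactants: 7
Product: 8 [6-methoxy-2,4-bis(methoxymethoxy)-3-(3-methylbut-2-enyl)phenyl][4-(methoxymethoxy)phenyl]methanone
Conditions: Me2SO4, K2CO3, acetone, reflux
Reagents that add atoms: dimethyl sulfate, COS(=O)(=O)OC
Why: Williamson O-methylation of the only free phenol fixes the methoxy group ortho to the carbonyl and para to the prenyl group.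

**Step 6**
Reactants: 8
Product: 9 [2,4-dihydroxy-6-methoxy-3-(3-methylbut-2-enyl)phenyl](4-hydroxyphenyl)methanone
Conditions: 3 M HCl, MeOH, rt → 40 °C
Reagents that add atoms: none
Why: Mild acetal solvolysis removes all three MOM groups while the aryl methyl ether and, at low temperature, the prenyl alkene survive.

**Step 7**
Reactants: 9; 10 3-methylbut-2-enal (prenal)
Product: 11 Vismiaphenone F, [7-hydroxy-5-methoxy-2,2-dimethyl-8-(3-methylbut-2-enyl)-2H-chromen-6-yl](4-hydroxyphenyl)methanone
Conditions: EDDA (20 mol %), xylene, 130 °C
Reagents that add atoms: none (besides reactant 10)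
Why: Knoevenagel-type condensation at the single free ring-A CH gives an ortho-quinone methide that closes by oxa-6π electrocyclisation through the only adjacent free oxygen (the para-OH, since the other neighbour is OMe), so the chromene regiochemistry is fixed.

## Compound list

1 | phloroglucinol (benzene-1,3,5-triol) | Oc1cc(O)cc(O)c1 | starting material
2 | 4-hydroxybenzonitrile | N#Cc1ccc(O)cc1 | starting material
3 | (4-hydroxyphenyl)(2,4,6-trihydroxyphenyl)methanone | O=C(c1ccc(O)cc1)c1c(O)cc(O)cc1O | intermediate
4 | [2-hydroxy-4,6-bis(methoxymethoxy)phenyl][4-(methoxymethoxy)phenyl]methanone | COCOc1ccc(cc1)C(=O)c1c(O)cc(OCOC)cc1OCOC | intermediate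
5 | 3-methylbut-2-en-1-ol (prenol) | CC(C)=CCO | starting material
6 | [2,4-bis(methoxymethoxy)-6-(3-methylbut-2-enyloxy)phenyl][4-(methoxymethoxy)phenyl]methanone | COCOc1ccc(cc1)C(=O)c1c(OCC=C(C)C)cc(OCOC)cc1OCOC | intermediate
7 | [6-hydroxy-2,4-bis(methoxymethoxy)-3-(3-methylbut-2-enyl)phenyl][4-(methoxymethoxy)phenyl]methanone | COCOc1ccc(cc1)C(=O)c1c(O)cc(OCOC)c(CC=C(C)C)c1OCOC | intermediate
8 | [6-methoxy-2,4-bis(methoxymethoxy)-3-(3-methylbut-2-enyl)phenyl][4-(methoxymethoxy)phenyl]methanone | COCOc1ccc(cc1)C(=O)c1c(OC)cc(OCOC)c(CC=C(C)C)c1OCOC | intermediate
9 | [2,4-dihydroxy-6-methoxy-3-(3-methylbut-2-enyl)phenyl](4-hydroxyphenyl)methanone | COc1cc(O)c(CC=C(C)C)c(O)c1C(=O)c1ccc(O)cc1 | intermediate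
10 | 3-methylbut-2-enal (prenal) | CC(C)=CC=O | starting material
11 | Vismiaphenone F, [7-hydroxy-5-methoxy-2,2-dimethyl-8-(3-methylbut-2-enyl)-2H-chromen-6-yl](4-hydroxyphenyl)methanone (achiral) | COc1c2c(c(CC=C(C)C)c(O)c1C(=O)c1ccc(O)cc1)OC(C)(C)C=C2 | target

## Summary

Total step count: 7. Longest linear sequence: 7 (fully linear from phloroglucinol).

Three steps most likely to fail, each with a fallback that changes the approach:

1. **Step 4 (Claisen–Cope).** The rearrangement may stop at the ortho 1,1-dimethylallyl isomer or give mixtures. Fallback: drop the O→C transfer and build ring A by directed ortho-metalation. Start from 3,5-bis(methoxymethoxy)anisole, lithiate between the two OMOM groups and trap with prenyl bromide (CuI), then lithiate ortho to OMe, add to 4-(methoxymethoxy)benzaldehyde and oxidise (MnO2 or DMP). This converges on compound 8.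

2. **Step 6 (acidic MOM removal).** The prenyl group sits between two phenols and can cyclise to a 2,2-dimethylchroman under acid. Fallback: change the protecting-group strategy from step 2 onward to silyl ethers (TBS or TIPS, which also leave the chelated OH free), so the final unmasking uses fluoride (TBAF/AcOH) and no Brønsted acid.

3. **Step 7 (prenal annulation).** The reacting carbon is on an acyl-deactivated ring and flanked by OMe, so conversion may be low. Fallback: build the pyran stepwise with ring B kept protected (for example as a TIPS ether, available through the DoM variant using 4-(TIPSO)benzaldehyde). Alkylate the free 4-OH with 3-chloro-3-methylbut-1-yne (K2CO3, KI, CuI), heat to trigger aryl propargyl Claisen/1,5-H shift/oxa-6π closure onto the only open ortho carbon, then desilylate with TBAF.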